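Naphthalene-1,4-dione locants are used. The hydroxyquinone ring is cut between C3 and C4: C4=O and C2–OH are the 1,3-dioxygen pair of a naphthalene-1,3-diol, that is an aryl ester plus an ortho acetonyl group, both hidden in the enol lactone of a 3-methylisocoumarin. In one pot, a pyranone-derived exocyclic ketene acetal diene and an aroyl ynone already carrying the pyranonylmethyl arm build the benzenoid ring by Diels–Alder benzannulation; methoxide then opens the lactone, the methyl-ketone enolate closes C3–C4, and air installs oxygen at C1. The step exploits the 1,3-relation of O–C2 and O–C4, the peri C5–OH (the former acetal carbon) and the oxidizable C1–H para to C4–OH.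

Key step: step 7

Remark: the target is achiral and is taken as the 2-hydroxy-1,4-dione tautomer drawn; the two propargylic carbinols of the route are racemic and their centre is removed by oxidation.

Step 1
Reactants: 1 pent-3-yn-2-one; 2 dimethyl malonate
Product: 3 methyl 4,6-dimethyl-2-oxo-2H-pyran-3-carboxylate
Conditions: NaOMe (0.2 equiv), MeOH, 0 °C to rt; AcOH quench
Reagents that add atoms: none
Why: Michael addition of the malonate anion to the ynone carbon remote from the carbonyl, then 6-exo-trig lactonization of the dienolate oxygen onto one ester with loss of methanol, should give the pyranone (the classical 2-pyranone synthesis from acetylenic ketones and malonates).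

Step 2
Reactants: 3 methyl 4,6-dimethyl-2-oxo-2H-pyran-3-carboxylate
Product: 4 3-[methoxy(trimethylsilyloxy)methylidene]-6-methyl-4-methylidene-3,4-dihydro-2H-pyran-2-one
Conditions: LiN(SiMe3)2, Me3SiCl (in situ quench), THF, −78 °C; filtration under Ar, used crude
Reagents that add atoms: chlorotrimethylsilane, C[Si](C)(C)Cl
Why: Kinetic γ-deprotonation of this vinylogous malonate at the 4-methyl group (the one next to the ester carbonyl, as in alkylidene malonates) and O-silylation of the ester enolate should give the s-cis-locked exocyclic ketene acetal diene (silyl ketene acetal formation; the O-silyl isomers interconvert by silyl shift and only this one can act as a diene).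

Step 3
Reactants: 5 4-methoxy-6-methyl-2H-pyran-2-one
Product: 6 6-(bromomethyl)-4-methoxy-2H-pyran-2-one
Conditions: NBS, AIBN (cat.), PhCF3, 85 °C
Reagents that add atoms: N-bromosuccinimide, O=C1CCC(=O)N1Br
Why: Wohl–Ziegler radical bromination should take place at the 6-methyl group, the allylic position of the dienyl lactone.

Step 4
Reactants: 7 2,4-dimethoxy-6-methylbenzaldehyde
Product: 8 1-(2,4-dimethoxy-6-methylphenyl)prop-2-yn-1-ol (racemic)
Conditions: HC≡CMgBr, THF, 0 °C; aq. NH4Cl
Reagents that add atoms: ethynylmagnesium bromide, C#C[Mg]Br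
Why: Grignard addition to the aldehyde should give the propargylic carbinol; the new centre is racemic and is removed in step 6.

Step 5
Reactants: 8 1-(2,4-dimethoxy-6-methylphenyl)prop-2-yn-1-ol (racemic); 6 6-(bromomethyl)-4-methoxy-2H-pyran-2-one
Product: 9 6-[4-(2,4-dimethoxy-6-methylphenyl)-4-hydroxybut-2-yn-1-yl]-4-methoxy-2H-pyran-2-one (racemic)
Conditions: CuI (0.2 equiv), NaI (0.2 equiv), K2CO3 (1.5 equiv), DMF, rt
Reagents that add atoms: none
Why: The copper acetylide formed under carbonate should alkylate the allylic-type bromide by SN2 (copper-mediated alkyne–allyl halide coupling to a skipped enyne), while K2CO3 is too weak to deprotonate the carbinol.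

Step 6
Reactants: 9 6-[4-(2,4-dimethoxy-6-methylphenyl)-4-hydroxybut-2-yn-1-yl]-4-methoxy-2H-pyran-2-one (racemic)
Product: 10 6-[4-(2,4-dimethoxy-6-methylphenyl)-4-oxobut-2-yn-1-yl]-4-methoxy-2H-pyran-2-one
Conditions: Dess–Martin periodinane, CH2Cl2, 0 °C to rt
Reagents that add atoms: none
Why: Dess–Martin oxidation of the secondary propargylic alcohol should give the ynone under non-basic conditions that do not trigger propargyl-to-allenyl isomerization of the doubly activated methylene.

Step 7
Reactants: 10 6-[4-(2,4-dimethoxy-6-methylphenyl)-4-oxobut-2-yn-1-yl]-4-methoxy-2H-pyran-2-one; 4 3-[methoxy(trimethylsilyloxy)methylidene]-6-methyl-4-methylidene-3,4-dihydro-2H-pyran-2-one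
Product: 14 6-(2,4-dimethoxy-6-methylbenzoyl)-2,5-dihydroxy-7-[(4-methoxy-2-oxo-2H-pyran-6-yl)methyl]naphthalene-1,4-dione, via isocoumarin 11 (not isolated), via keto ester 12 (not isolated), via naphthalenetriol 13 (not isolated)
Conditions: 4 (1.5 equiv), PhMe, 100 °C; then NaOMe (5 equiv), MeOH–THF, 60 °C, Ar; then AcOH to pH 8, O2 (1 atm), rt
Reagents that add atoms: dioxygen, O=O
Why: The s-cis-locked ketene acetal diene 4 (largest HOMO coefficient at its CH2 terminus) should add to ynone 10 (largest LUMO coefficient at the alkyne carbon remote from the carbonyl) in a normal-demand Diels–Alder reaction that re-forms the pyranone ring, and loss of Me3SiOMe (thermally or on methoxide addition) aromatizes the adduct to isocoumarin 11; methoxide then opens the enol lactone to keto ester 12, whose methyl-ketone enolate attacks the ester carbonyl to form the C3–C4 bond and, after enolization, triol 13, which O2 oxidizes at C1 to hydroxyquinone 14. The closest known reaction types are the vinylketene silyl acetal/ynone Diels–Alder synthesis of salicylates, the alkoxide-induced rearrangement of enol lactones to cyclic 1,3-diketones (benzylidenephthalide to 2-phenylindane-1,3-dione, here in its six-ring version), the Claisen cyclization of 2-(2-oxopropyl)benzoates and the autoxidation of 1,3,8-trihydroxynaphthalene to 2-hydroxyjuglone. The benzenoid ring closes by [4+2] cycloaddition and the quinone ring by a 6-(enolendo)-exo-trig Claisen (Dieckmann-type) acyl substitution; no stereocentre is formed. Regiochemistry of the cycloaddition rests on the matched polarization of ketene acetal and ynone, which puts the acetal carbon (later C5–OH) next to the aroyl-bearing carbon and the CH2 terminus next to the carbon carrying the pyranonylmethyl group. C- over O-acylation is secured thermodynamically, because lactone 11 and ester 12 interconvert under methoxide, the benzylic enolate cannot C-acylate (four-membered ring), and only the methyl enolate leads to the aromatic diolate that drains the equilibrium. Oxidation is confined to the triol ring by buffering to pH 8 before O2 is admitted, so that the benzylic methylene is not deprotonated.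

Step 8
Reactants: 14 6-(2,4-dimethoxy-6-methylbenzoyl)-2,5-dihydroxy-7-[(4-methoxy-2-oxo-2H-pyran-6-yl)methyl]naphthalene-1,4-dione
Product: 15 6-(2,4-dihydroxy-6-methylbenzoyl)-2,5-dihydroxy-7-[(4-hydroxy-2-oxo-2H-pyran-6-yl)methyl]naphthalene-1,4-dione
Conditions: BBr3 (8 equiv), CH2Cl2, −78 °C to rt; H2O
Reagents that add atoms: none
Why: BBr3 ether cleavage (Lewis acid coordination, bromide SN2 at methyl) should remove the two aryl methyl ethers and the vinylogous-ester methyl ether of the pyranone, and hydrolysis of the borates on work-up should give the target.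

Compound list
1 | pent-3-yn-2-one | CC#CC(C)=O | starting material
2 | dimethyl malonate | COC(=O)CC(=O)OC | starting material
3 | methyl 4,6-dimethyl-2-oxo-2H-pyran-3-carboxylate | COC(=O)C1=C(C)C=C(C)OC1=O | intermediate
4 | 3-[methoxy(trimethylsilyloxy)methylidene]-6-methyl-4-methylidene-3,4-dihydro-2H-pyran-2-one (either geometry of the acetal double bond) | COC(O[Si](C)(C)C)=C1C(=C)C=C(C)OC1=O | intermediate
5 | 4-methoxy-6-methyl-2H-pyran-2-one | COC1=CC(=O)OC(C)=C1 | starting material
6 | 6-(bromomethyl)-4-methoxy-2H-pyran-2-one | COC1=CC(=O)OC(CBr)=C1 | intermediate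
7 | 2,4-dimethoxy-6-methylbenzaldehyde | COc1cc(C)c(C=O)c(OC)c1 | starting material
8 | 1-(2,4-dimethoxy-6-methylphenyl)prop-2-yn-1-ol (racemic) | COc1cc(C)c(C(O)C#C)c(OC)c1 | intermediate
9 | 6-[4-(2,4-dimethoxy-6-methylphenyl)-4-hydroxybut-2-yn-1-yl]-4-methoxy-2H-pyran-2-one (racemic) | COc1cc(C)c(C(O)C#CCC2=CC(OC)=CC(=O)O2)c(OC)c1 | intermediate
10 | 6-[4-(2,4-dimethoxy-6-methylphenyl)-4-oxobut-2-yn-1-yl]-4-methoxy-2H-pyran-2-one | COc1cc(C)c(C(=O)C#CCC2=CC(OC)=CC(=O)O2)c(OC)c1 | intermediate
11 | 7-(2,4-dimethoxy-6-methylbenzoyl)-8-hydroxy-6-[(4-methoxy-2-oxo-2H-pyran-6-yl)methyl]-3-methyl-1H-isochromen-1-one | O=C1OC(C)=Cc2cc(CC3=CC(OC)=CC(=O)O3)c(C(=O)c3c(C)cc(OC)cc3OC)c(O)c12 | intermediate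
12 | methyl 3-(2,4-dimethoxy-6-methylbenzoyl)-2-hydroxy-4-[(4-methoxy-2-oxo-2H-pyran-6-yl)methyl]-6-(2-oxopropyl)benzoate | COC(=O)c1c(CC(C)=O)cc(CC2=CC(OC)=CC(=O)O2)c(C(=O)c2c(C)cc(OC)cc2OC)c1O | intermediate
13 | 7-(2,4-dimethoxy-6-methylbenzoyl)-6-[(4-methoxy-2-oxo-2H-pyran-6-yl)methyl]naphthalene-1,3,8-triol | Oc1cc(O)c2c(O)c(C(=O)c3c(C)cc(OC)cc3OC)c(CC3=CC(OC)=CC(=O)O3)cc2c1 | intermediate
14 | 6-(2,4-dimethoxy-6-methylbenzoyl)-2,5-dihydroxy-7-[(4-methoxy-2-oxo-2H-pyran-6-yl)methyl]naphthalene-1,4-dione | COc1cc(C)c(C(=O)c2c(CC3=CC(OC)=CC(=O)O3)cc3c(c2O)C(=O)C=C(O)C3=O)c(OC)c1 | intermediate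
15 | 6-(2,4-dihydroxy-6-methylbenzoyl)-2,5-dihydroxy-7-[(4-hydroxy-2-oxo-2H-pyran-6-yl)methyl]naphthalene-1,4-dione | Cc1cc(O)cc(O)c1C(=O)c1c(Cc2cc(O)cc(=O)o2)cc2c(c1O)C(=O)C=C(O)C2=O | target

Total step count: 8. Longest linear sequence: 5 steps (steps 4, 5, 6, 7, 8).

Steps most likely to fail

Step 7. The cycloaddition may be sluggish at the hindered ynone. The O-to-C acyl transfer may stall because the phenoxide-flanked ester is deactivated and the lactone re-closes. Methoxide may open the methoxypyranone, or the benzylic methylene may autoxidize. Fallback: a stepwise, protected sequence that sets out from isocoumarin 11, isolated after the cycloaddition stage (PhMe, 100 °C; dilute HCl work-up), and comes back at target 15. MeI, K2CO3, acetone should mask the phenol as the 8-O-methyl isocoumarin F1. Catalytic NaOMe in MeOH at 0 °C, quenched with AcOH, should open the lactone to the keto ester F2. Kinetic Claisen cyclization with LiN(SiMe3)2 (4 equiv), THF, −78 to 0 °C, should give the 8-methoxynaphthalene-1,3-diol F3. Oxidation with potassium nitrosodisulfonate, (KSO3)2NO, in KH2PO4-buffered aqueous acetone should give the 5-O-methyl hydroxyquinone F4. BBr3 as in step 8 should then cleave all four methyl ethers to 15.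

Step 2. Deprotonation may compete at the 6-methyl group, silylation may occur on carbon, and the quinodimethane-like diene may dimerize or hydrolyse. Fallback: sets out from ynone 10 and commercial dimethyl 2-(propan-2-ylidene)malonate and comes back at keto ester 12, which is then carried through the methoxide and O2 stages of step 7. LiN(iPr)2 and Me3SiCl should convert the malonate, whose two methyl groups are equivalent, into the acyclic ketene acetal diene F5. Its Diels–Alder reaction with 10 (PhMe, 100 °C, then dilute acid) should give the 6-methylsalicylate F6. Lateral lithiation of F6 as its trianion (LiN(iPr)2, 3.3 equiv, THF, −78 °C; the o-toluate carbanion forms last and reacts first) and acylation with N-methoxy-N-methylacetamide should give 12.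

Step 5. A base-induced prototropic shift of the doubly activated methylene (propargyl-to-allenyl isomerization) and oxidative alkyne homocoupling may erode the coupling. Fallback: a base-free sequence that sets out from bromide 6 and comes back at ynone 10. Stille coupling of 6 with tributyl[(trimethylsilyl)ethynyl]stannane (Pd(PPh3)4, zerovalent palladium, THF, 60 °C) should give the silylalkyne F7. Friedel–Crafts-type acylative desilylation of F7 with the acid chloride F8 (from commercial 2,4-dimethoxy-6-methylbenzoic acid and oxalyl chloride), AlCl3, CH2Cl2, −20 °C, should give 10 directly, without carbinol, carbonate base or oxidation.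

Further compounds
F1 | step 7 | 7-(2,4-dimethoxy-6-methylbenzoyl)-8-methoxy-6-[(4-methoxy-2-oxo-2H-pyran-6-yl)methyl]-3-methyl-1H-isochromen-1-one | O=C1OC(C)=Cc2cc(CC3=CC(OC)=CC(=O)O3)c(C(=O)c3c(C)cc(OC)cc3OC)c(OC)c12
F2 | step 7 | methyl 3-(2,4-dimethoxy-6-methylbenzoyl)-2-methoxy-4-[(4-methoxy-2-oxo-2H-pyran-6-yl)methyl]-6-(2-oxopropyl)benzoate | COC(=O)c1c(CC(C)=O)cc(CC2=CC(OC)=CC(=O)O2)c(C(=O)c2c(C)cc(OC)cc2OC)c1OC
F3 | step 7 | 7-(2,4-dimethoxy-6-methylbenzoyl)-8-methoxy-6-[(4-methoxy-2-oxo-2H-pyran-6-yl)methyl]naphthalene-1,3-diol | Oc1cc(O)c2c(OC)c(C(=O)c3c(C)cc(OC)cc3OC)c(CC3=CC(OC)=CC(=O)O3)cc2c1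
F4 | step 7 | 6-(2,4-dimethoxy-6-methylbenzoyl)-2-hydroxy-5-methoxy-7-[(4-methoxy-2-oxo-2H-pyran-6-yl)methyl]naphthalene-1,4-dione | COc1cc(C)c(C(=O)c2c(CC3=CC(OC)=CC(=O)O3)cc3c(c2OC)C(=O)C=C(O)C3=O)c(OC)c1
F5 | step 2 | methyl 2-[methoxy(trimethylsilyloxy)methylidene]-3-methylbut-3-enoate | COC(O[Si](C)(C)C)=C(C(C)=C)C(=O)OC
F6 | step 2 | methyl 3-(2,4-dimethoxy-6-methylbenzoyl)-2-hydroxy-4-[(4-methoxy-2-oxo-2H-pyran-6-yl)methyl]-6-methylbenzoate | COC(=O)c1c(C)cc(CC2=CC(OC)=CC(=O)O2)c(C(=O)c2c(C)cc(OC)cc2OC)c1O
F7 | step 5 | 4-methoxy-6-[3-(trimethylsilyl)prop-2-yn-1-yl]-2H-pyran-2-one | COC1=CC(=O)OC(CC#C[Si](C)(C)C)=C1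
F8 | step 5 | 2,4-dimethoxy-6-methylbenzoyl chloride | COc1cc(C)c(C(Cl)=O)c(OC)c1
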